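## Structural features

The target (17) is an isoflavone: a benzene ring A is fused to a 4-pyranone ring C, and a para-oxygenated phenyl ring B sits on C3. Ring A is substituted at every position except C8. The C5 hydroxyl (hydrogen-bonded to the C4 carbonyl), the C6 methoxy group and the C7 hydroxyl are contiguous, and O1 is attached at C8a, so the ring has a 1,2,3,5-tetraoxygen pattern with the methylated oxygen in the middle of three. The ring B oxygen is a 3-methylbut-2-enyl (prenyl) ether, whereas both ring A phenols are free. The target has no stereocentre, so none stand next to each other; the route creates only a transient tertiary carbinol at C3, which is erased when the C2–C3 double bond is formed. The fragile groups are the prenyl ether (ionised by strong acid, cleaved by Lewis acids and by zerovalent palladium, lost on hydrogenation), ring C (opened at C2 by hydroxide) and the electron-rich phenols. The real difficulty is differentiation rather than skeleton: three phenolic oxygens must end as one prenyl ether and two free hydroxyls beside a methyl ether, and ring C must be closed without disturbing the prenyl group. The key step uses the fact that C4 is a ketone carbon on C4a, while C3 carries ring B and is linked through C2 to O1. Once water is formally added across C2–C3, the C3–C4 bond is the bond of an α-hydroxy ketone. It can be made from an acyl anion at C4 and an aryl ketone carbonyl at C3, the two being tethered by the O1–C2 ether.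

## Logic of the disconnections

17 ⇒ 15. The O–H bonds at O5 and O7 are exchanged for O–CH2OMe acetal bonds (16 is the half-way stage). Free phenols would protonate a carbene, consume base and compete in O-alkylation, whereas small acetals are inert to base, nucleophiles and the dehydrating reagent. The gain is that the ring B ether is the only sensitive oxygen function left to manage. The forward step must cleave two acetals beside an allylic aryl ether; it relies on the far easier ionisation of an O–CH2–O unit than of an allyl–O bond.

15 ⇒ 13. Water is added retrosynthetically across C2=C3, with the hydroxyl on C3. This turns the vinylogous ester of ring C into an α-hydroxy ketone and exposes C3–C4 as a benzoin-type bond. The price is one stereocentre, which is irrelevant because it is destroyed again. The forward elimination must go toward C2 (the only carbon with β-hydrogens) and must not use acid.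

13 ⇒ 11. The C3–C4 bond is cut, which opens ring C and removes the tertiary carbinol. What remains is an aldehyde on ring A and an aryl ketone, joined by the O1–C2 ether so that the two carbonyl carbons are five atoms apart. The forward step must invert the polarity of a hindered, electron-rich aldehyde in the presence of an enolisable ketone.

11 ⇒ 6 + 9. The O1–C2 ether bond is cut (10 is the transient activated form of 9). This divides the molecule into two fragments of similar size, one per aromatic ring. The forward O-alkylation must stop at the ether and not continue to an aldol closure.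

9 ⇒ 7 + 8. The allylic C–O bond of the ring B ether is cut. Both pieces are commercial. The forward ether formation has to be run without free phenoxide, because the α-chloro ketone is itself an electrophile.

6 ⇒ 4. The bond between C4a and the formyl carbon is cut (5 is the hydroxymethyl stage). Because 4 is symmetric, both carbons ortho to its free hydroxyl are equivalent and the para carbon is blocked, so no regiochemical question arises. The forward step needs an ortho-selective formylation that spares the acetals.

4 ⇒ 2. The C8a–O bond is replaced by C–H (3 is the borylated stage). This C–H is the only one of 2 without an ortho substituent. The forward step needs a sterically governed C–H functionalisation followed by oxidation.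

2 ⇒ 1. The two acetal O–C bonds are cut, giving a commercial diol that already contains the O–C(OMe)–O triad of C5, C6 and C7.

## Other disconnections considered

Alternative 1: The cut is through C4a–C5 and C8–C8a, so ring A is assembled from acyclic pieces. In the forward sense 1,2-dimethoxy-1,3-bis(trimethylsilyloxy)buta-1,3-diene A1 and methyl 3-bromopropiolate A2 would combine in a (4+2) cycloaddition, and loss of methanol would aromatise the adduct to methyl 6-bromo-2,4-dihydroxy-3-methoxybenzoate A3.
- In its favour: the polarity match (nucleophilic CH2 terminus of A1 with the β-carbon of the ynoate) should place all five ring A substituents in one step. The ester carbon is already C4 and the bromine marks C8a.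
- Where it is equal or better: on control of the ring A pattern it equals the chosen plan, which relies on the symmetry of 4. It is better in that C4 arrives attached and no C–H borylation with [Ir(OMe)(cod)]2 is needed.
- Against it: it builds the one ring that can be bought with the correct oxygen triad (1). After A3 nothing of ring C exists. Two phenols must be protected, the ester must become the benzyl ketone carrying ring B, C2 must be added, and O1–C8a must be closed by a C–O coupling (for example with CuI) on a hindered, electron-rich aryl bromide.
- Reagents and mechanism: A1 is a tetrasubstituted, moisture-sensitive ketene acetal whose reactive s-cis form is crowded by its internal methoxy group. A2 is a labile bromoalkyne that can undergo substitution at bromine instead of cycloaddition. The chosen plan puts its uncertainty into one catalytic ring closure.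
- Step economy: clearly worse, with roughly five further steps after the key step against two.

Alternative 2: The cut is C4–C4a. In the forward sense (Z)-2-[4-(benzyloxy)phenyl]-3-[4-methoxy-3,5-bis(2,2-dimethylpropanoyloxy)phenoxy]prop-2-enoic acid A4 would be converted with oxalyl chloride into its acid chloride A5. Ionisation with SnCl4 would then acylate the ring carbon ortho to the ether oxygen, giving 3-[4-(benzyloxy)phenyl]-6-methoxy-4-oxo-4H-chromene-5,7-diyl bis(2,2-dimethylpropanoate) A6.
- Where it is equal or better: ring C would appear directly at the chromone oxidation level with no stereocentre and no dehydration, which is better than the chosen plan. The symmetric aryloxy ring removes any regiochemical question, which equals the chosen plan.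
- Against it, electronically: the acylium ion is a stabilised, mild electrophile. It must attack a carbon flanked by a pivaloyloxy group on a ring whose ester oxygens donate only weakly.
- Against it, functional groups: SnCl4 invites Fries migration of the pivaloyl groups and cleavage of the benzyl ether, and it excludes a prenyl ether. Ring B therefore carries a benzyl placeholder. After the closure this costs debenzylation without saturating C2=C3, prenylation, and basic removal of two pivalates from a base-sensitive ring C, which is three steps against two.
- Against it, precursor: only the Z isomer of A4 can cyclise, and liberating its carboxylic acid beside two aryl esters is a further constraint.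
- Comparison: the reagents are simpler than a carbene catalyst, but the chosen plan is mechanistically better matched to this substitution pattern and shorter overall.

Alternative 3: The cuts are O1–C8a and C4–C4a, so ring C is formed by annulating both of its bonds to ring A. In the forward sense CsF would convert 4-methoxy-3,5-bis(methoxymethoxy)-2-(trimethylsilyl)phenyl trifluoromethanesulfonate A7 into 4-methoxy-3,5-bis(methoxymethoxy)benzyne A8. The enolate oxygen of methyl 2-[4-(3-methylbut-2-enyloxy)phenyl]-3-oxopropanoate A9 would add at C8a, and the C4a anion would attack the ester to give 6-methoxy-5,7-bis(methoxymethoxy)-3-[4-(3-methylbut-2-enyloxy)phenyl]-4H-chromen-4-one A10, which is the same compound as 15.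
- Where it is equal or better: it is the most convergent option and better than the chosen plan after the key step, since it would reach 15 without the hydroxy ketone and without dehydration. Fluoride conditions are as kind to the acetals and the prenyl ether as the carbene conditions. Regiocontrol by the C5 oxygen, which favours attack at the distal aryne carbon and places the anion next to the oxygen, is as good as control by symmetry.
- Against it, mechanism: a β-oxo ester enolate is ambident and normally engages arynes through carbon, leading to α-arylation or insertion into the C–C bond. Nothing in A9 enforces the O-attack that the annulation needs. The aryl anion can also be protonated by the acidic A9 before acyl transfer.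
- Against it, precursor: A7 is a pentasubstituted silyl triflate that would take about three steps from 4.
- Comparison: overall length comes out similar to the chosen plan, but the decisive step is less secure, whereas the chosen closure is a known reaction type on this substrate class.

Key step: step 6

Remarks on the chemistry:
- The precursor 11 and the product 13 are isomers (C25H30O9). In 11 the formyl carbon becomes C4, the ring carbon bearing it C4a, and the ring carbon bearing the ether oxygen C8a. Names and SMILES are mutually consistent and need no correction.
- "Safe" is read as chemically reliable.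
- Because the C3 centre of 13 is destroyed in step 7, an achiral carbene precursor is used and 13 is carried on as the racemate.

## Route

Step 1
Reactants: 1 2-methoxybenzene-1,3-diol (2-methoxyresorcinol)
Product: 2 2-methoxy-1,3-bis(methoxymethoxy)benzene
Conditions: MOMCl (2.6 equiv), iPr2NEt (3 equiv), CH2Cl2, 0 °C to rt
Reagents that add atoms: chloromethyl methyl ether (MOMCl), COCCl
Why: Double O-alkylation of the phenols by the highly reactive α-chloro ether (methoxymethyl protection); the substrate is symmetric, so no selectivity is required, and the acetals tolerate every basic and nucleophilic step that follows.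

Step 2
Reactants: 2 2-methoxy-1,3-bis(methoxymethoxy)benzene
Product: 4 4-methoxy-3,5-bis(methoxymethoxy)phenol, via aryl pinacol boronate 3 (not isolated)
Conditions: [Ir(OMe)(cod)]2 (1.5 mol%), 4,4'-di-tert-butyl-2,2'-bipyridine (3 mol%), B2pin2 (1.0 equiv), THF, 70 °C; then aq. NaOH, 30% H2O2, 0 °C
Reagents that add atoms: hydrogen peroxide, OO
Why: Sterically governed C–H borylation with [Ir(OMe)(cod)]2 and the bipyridine ligand should take the only C–H of 2 that has no ortho substituent (para to the methoxy group); the boronate is oxidised in the same flask by 1,2-shift of the aryl group from boron to oxygen (one-pot borylation–oxidation), and the basic peroxide conditions leave the acetals intact.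

Step 3
Reactants: 4 4-methoxy-3,5-bis(methoxymethoxy)phenol
Product: 6 2-hydroxy-5-methoxy-4,6-bis(methoxymethoxy)benzaldehyde, via salicyl alcohol 5 (not isolated)
Conditions: MgCl2 (2 equiv), Et3N (4 equiv), (CH2O)n (6 equiv), MeCN, reflux; cold aq. NH4Cl work-up
Reagents that add atoms: formaldehyde (used as paraformaldehyde), C=O
Why: Magnesium-mediated ortho-formylation (Casnati–Skattebøl type): the chloromagnesium phenoxide ArOMgCl delivers formaldehyde to the ortho carbon through a chelate, and the benzylic alkoxide 5 is oxidised by a second formaldehyde through hydride transfer. Both ortho carbons of 4 are equivalent and the para carbon is blocked, so one aldehyde should result, and the chelated product resists a second formylation.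

Step 4
Reactants: 7 2-chloro-1-(4-hydroxyphenyl)ethanone; 8 3-methylbut-2-en-1-ol (prenyl alcohol)
Product: 9 2-chloro-1-[4-(3-methylbut-2-enyloxy)phenyl]ethanone
Conditions: PPh3 (1.2 equiv) and DIAD (1.2 equiv) premixed, THF, 0 °C; then 8 (1.2 equiv), then 7, 0 °C to rt
Reagents that add atoms: none
Why: Mitsunobu etherification: the acidic para-acyl phenol protonates the betaine and its phenoxide displaces the oxyphosphonium of 8 by SN2 at the unhindered primary allylic carbon. Forming the betaine first leaves no free PPh3 to quaternise the α-chloro ketone, and the absence of free base prevents phenoxide attack on the chloro ketone of another molecule.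

Step 5
Reactants: 6 2-hydroxy-5-methoxy-4,6-bis(methoxymethoxy)benzaldehyde; 9 2-chloro-1-[4-(3-methylbut-2-enyloxy)phenyl]ethanone
Product: 11 3-methoxy-2,4-bis(methoxymethoxy)-6-{2-[4-(3-methylbut-2-enyloxy)phenyl]-2-oxoethoxy}benzaldehyde, via iodo ketone 10 (not isolated)
Conditions: K2CO3 (1.5 equiv), KI (10 mol%), DMF, rt
Reagents that add atoms: none
Why: Williamson etherification of the phenoxide of 6 with the α-halo ketone, accelerated by in situ Finkelstein exchange to 10. Room temperature and a heterogeneous weak base are chosen so that the product is not carried on to the Rap–Stoermer aldol closure, which needs heating.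

Step 6
Reactants: 11 3-methoxy-2,4-bis(methoxymethoxy)-6-{2-[4-(3-methylbut-2-enyloxy)phenyl]-2-oxoethoxy}benzaldehyde
Product: 13 racemic 3-hydroxy-6-methoxy-5,7-bis(methoxymethoxy)-3-[4-(3-methylbut-2-enyloxy)phenyl]chroman-4-one, via Breslow intermediate 12 (not isolated)
Conditions: 2-(pentafluorophenyl)-6,7-dihydro-5H-pyrrolo[2,1-c][1,2,4]triazol-2-ium tetrafluoroborate (20 mol%), Et3N (20 mol%), THF (0.05 M), rt to 40 °C, Ar
Reagents that add atoms: none
Why: Et3N releases a small equilibrium amount of the triazolylidene, which adds to the aldehyde carbon of 11; proton transfer gives the hydroxy-enamine 12, an acyl anion equivalent centred on the future C4. Its nucleophilic carbon attacks the aryl ketone carbonyl held five atoms away, forming C3–C4, and collapse of the adduct expels the carbene and leaves the C4 ketone beside the tertiary alcohol at C3. The closest known reaction type is the carbene-catalysed intramolecular crossed aldehyde–ketone benzoin cyclisation of 2-(2-oxoalkoxy)benzaldehydes to 3-hydroxychroman-4-ones. Ring C closes in the 6-exo-trig mode, the attacked C=O being exocyclic to the new six-membered ring. The C3 stereocentre is formed without any controlling element because the precatalyst is achiral; 13 is racemic by design and the centre disappears in step 7. The selectivity required is chemoselectivity: addition of the acyl anion equivalent to the ketone must outrun amine-mediated enolisation of the O–CH2–C(=O) unit with aldol closure onto the aldehyde (the benzofuran pathway) and intermolecular aldehyde–aldehyde benzoin. The substrate secures this through the short tether, which makes the ketone the only electrophile within reach of C4, and through the two ortho oxygens of the aldehyde, which hinder dimerisation; the acidic pentafluorophenyl triazolium lets a weak amine act as base, so enolate concentration stays negligible and the prenyl and methoxymethyl ethers are untouched.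

Step 7
Reactants: 13 racemic 3-hydroxy-6-methoxy-5,7-bis(methoxymethoxy)-3-[4-(3-methylbut-2-enyloxy)phenyl]chroman-4-one
Product: 15 6-methoxy-5,7-bis(methoxymethoxy)-3-[4-(3-methylbut-2-enyloxy)phenyl]-4H-chromen-4-one, via sulfamate ester 14 (not isolated)
Conditions: Burgess reagent (2.5 equiv), THF, rt to 60 °C
Reagents that add atoms: none
Why: Burgess dehydration: the tertiary alcohol is sulfamoylated to 14, which undergoes thermal syn-elimination with a hydrogen of C2, the only carbon carrying β-hydrogens, so the double bond can form only across C2–C3. The conditions are neutral and spare the acetals and the prenyl ether, and formation of the conjugated chromone drives the elimination.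

Step 8
Reactants: 15 6-methoxy-5,7-bis(methoxymethoxy)-3-[4-(3-methylbut-2-enyloxy)phenyl]-4H-chromen-4-one
Product: 17 5,7-dihydroxy-6-methoxy-3-[4-(3-methylbut-2-enyloxy)phenyl]-4H-chromen-4-one, via mono-MOM isoflavone 16 (not isolated)
Conditions: HCl (0.5 M in MeOH), CH2Cl2 co-solvent, 0 °C to rt
Reagents that add atoms: none
Why: Acid-catalysed transacetalisation to methanol: the C5 acetal, assisted by the peri carbonyl, should go first (16), then the C7 acetal, whose phenol is a good leaving group. Ionisation of an O–CH2–OMe unit to a methoxymethyl cation is far easier than ionisation of the prenyl–O bond of the less acidic ring B phenol, so dilute acid at or below room temperature should leave the prenyl ether and its alkene intact.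

## Compound list

1 | 2-methoxybenzene-1,3-diol (2-methoxyresorcinol) | COc1c(O)cccc1O | starting material
2 | 2-methoxy-1,3-bis(methoxymethoxy)benzene | COCOc1cccc(OCOC)c1OC | intermediate
3 | 2-[4-methoxy-3,5-bis(methoxymethoxy)phenyl]-4,4,5,5-tetramethyl-1,3,2-dioxaborolane | COCOc1cc(B2OC(C)(C)C(C)(C)O2)cc(OCOC)c1OC | intermediate (not isolated)
4 | 4-methoxy-3,5-bis(methoxymethoxy)phenol | COCOc1cc(O)cc(OCOC)c1OC | intermediate
5 | 2-(hydroxymethyl)-4-methoxy-3,5-bis(methoxymethoxy)phenol (present as its magnesium alkoxide) | COCOc1cc(O)c(CO)c(OCOC)c1OC | intermediate (not isolated)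
6 | 2-hydroxy-5-methoxy-4,6-bis(methoxymethoxy)benzaldehyde | COCOc1cc(O)c(C=O)c(OCOC)c1OC | intermediate
7 | 2-chloro-1-(4-hydroxyphenyl)ethanone | O=C(CCl)c1ccc(O)cc1 | starting material
8 | 3-methylbut-2-en-1-ol (prenyl alcohol) | CC(C)=CCO | starting material
9 | 2-chloro-1-[4-(3-methylbut-2-enyloxy)phenyl]ethanone | CC(C)=CCOc1ccc(cc1)C(=O)CCl | intermediate
10 | 2-iodo-1-[4-(3-methylbut-2-enyloxy)phenyl]ethanone | CC(C)=CCOc1ccc(cc1)C(=O)CI | intermediate (not isolated)
11 | 3-methoxy-2,4-bis(methoxymethoxy)-6-{2-[4-(3-methylbut-2-enyloxy)phenyl]-2-oxoethoxy}benzaldehyde | O=Cc1c(OCC(=O)c2ccc(OCC=C(C)C)cc2)cc(OCOC)c(OC)c1OCOC | intermediate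
12 | hydroxy-enamine (Breslow intermediate): [2-(pentafluorophenyl)-2,5,6,7-tetrahydro-3H-pyrrolo[2,1-c][1,2,4]triazol-3-ylidene](3-methoxy-2,4-bis(methoxymethoxy)-6-{2-[4-(3-methylbut-2-enyloxy)phenyl]-2-oxoethoxy}phenyl)methanol | OC(=C1N(c2c(F)c(F)c(F)c(F)c2F)N=C2CCCN12)c1c(OCC(=O)c2ccc(OCC=C(C)C)cc2)cc(OCOC)c(OC)c1OCOC | intermediate (not isolated)
13 | racemic 3-hydroxy-6-methoxy-5,7-bis(methoxymethoxy)-3-[4-(3-methylbut-2-enyloxy)phenyl]chroman-4-one | COCOc1cc2OCC(O)(c3ccc(OCC=C(C)C)cc3)C(=O)c2c(OCOC)c1OC | intermediate
14 | triethylammonium salt of methyl N-({6-methoxy-5,7-bis(methoxymethoxy)-3-[4-(3-methylbut-2-enyloxy)phenyl]-4-oxochroman-3-yl}oxysulfonyl)carbamate (racemic) | CC[NH+](CC)CC.COC(=O)[N-]S(=O)(=O)OC1(COc2cc(OCOC)c(OC)c(OCOC)c2C1=O)c1ccc(OCC=C(C)C)cc1 | intermediate (not isolated)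
15 | 6-methoxy-5,7-bis(methoxymethoxy)-3-[4-(3-methylbut-2-enyloxy)phenyl]-4H-chromen-4-one | COCOc1cc2occ(-c3ccc(OCC=C(C)C)cc3)c(=O)c2c(OCOC)c1OC | intermediate
16 | 5-hydroxy-6-methoxy-7-(methoxymethoxy)-3-[4-(3-methylbut-2-enyloxy)phenyl]-4H-chromen-4-one | COCOc1cc2occ(-c3ccc(OCC=C(C)C)cc3)c(=O)c2c(O)c1OC | intermediate (not isolated)
17 | 5,7-dihydroxy-6-methoxy-3-[4-(3-methylbut-2-enyloxy)phenyl]-4H-chromen-4-one | COc1c(O)cc2occ(-c3ccc(OCC=C(C)C)cc3)c(=O)c2c1O | target

## Step count and risk

Total step count: 8. Longest linear sequence: 7 steps (1 → 2 → 4 → 6 → 11 → 13 → 15 → 17); step 4 is a one-step branch.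

Least certain steps:

Step 6 (key step). The most likely failure is slow addition of the carbene to an aldehyde that is electron-rich and flanked by two ortho oxygens. That leaves time for amine-mediated enolisation of the α-aryloxy ketone and aldol closure onto the aldehyde with dehydration, or for oxidation of the acyl anion equivalent by adventitious oxygen. The fallback sets out from 6 and comes back to the route at 15; it abandons umpolung and builds ring C as a 3-iodochromone that is then arylated.
- Addition of MeMgBr (excess, THF, 0 °C) to 6 should give 2-(1-hydroxyethyl)-4-methoxy-3,5-bis(methoxymethoxy)phenol F1.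
- MnO2 in CH2Cl2 should oxidise the benzylic alcohol to 1-[2-hydroxy-5-methoxy-4,6-bis(methoxymethoxy)phenyl]ethanone F2.
- N,N-Dimethylformamide dimethyl acetal (90 °C) should give (E)-3-(dimethylamino)-1-[2-hydroxy-5-methoxy-4,6-bis(methoxymethoxy)phenyl]prop-2-en-1-one F3.
- Iodine with pyridine in CHCl3 should close ring C with iodination to 3-iodo-6-methoxy-5,7-bis(methoxymethoxy)-4H-chromen-4-one F4.
- Suzuki–Miyaura coupling of F4 with 4,4,5,5-tetramethyl-2-[4-(3-methylbut-2-enyloxy)phenyl]-1,3,2-dioxaborolane F5 (from commercial 4-hydroxyphenylboronic acid pinacol ester, prenyl bromide and K2CO3), using Pd(dppf)Cl2 and K2CO3 in dioxane–water, should give 15.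
- Steps 4 to 7 are then not needed.

Step 8. The risk is acid-induced ionisation of the allylic C–O bond of the prenyl ether, or addition of HCl or methanol to its alkene, before the slower C7 acetal has been cleaved. The fallback sets out from 15 and comes back at 17; it replaces protic solvolysis by buffered silyl transfer. TMSOTf with 2,2'-bipyridyl in CH2Cl2 at 0 °C should convert both aryl acetals into silyl ethers, giving 6-methoxy-3-[4-(3-methylbut-2-enyloxy)phenyl]-5,7-bis(trimethylsilyloxy)-4H-chromen-4-one F6 with no free acid present. Addition of water should then hydrolyse the two aryl silyl ethers to 17.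

Step 5. The risk is over-reaction under carbonate: the O–CH2 carbon of the new ether attacks the aldehyde and dehydration gives an aroylbenzofuran. Alternatively, alkylation of the hindered, hydrogen-bonded phenoxide may be sluggish. The fallback sets out from 9 and comes back at 11; it forms the ether without base. HCO2Na in aqueous ethanol at reflux should displace chloride to give 2-[4-(3-methylbut-2-enyloxy)phenyl]-2-oxoethyl formate F7, which is hydrolysed in the same medium to 2-hydroxy-1-[4-(3-methylbut-2-enyloxy)phenyl]ethanone F8. Mitsunobu coupling of F8 with the acidic phenol 6 (PPh3, DIAD, THF) should then give 11 under neutral conditions, in which the aldol closure has no base to start it.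

Step 4. The risks are quaternisation of PPh3 by the α-chloro ketone, attack of phenoxide on the chloro ketone of a second molecule, and some SN2′ attack leading to the tertiary allylic ether. The fallback sets out from 8 and comes back at 11; it installs the halogen after the ether.
- Mitsunobu coupling of 8 with commercial 1-(4-hydroxyphenyl)ethanone should give 1-[4-(3-methylbut-2-enyloxy)phenyl]ethanone F9.
- LiHMDS and TMSCl in THF at −78 °C should give trimethyl({1-[4-(3-methylbut-2-enyloxy)phenyl]ethenyl}oxy)silane F10.
- NBS in THF at −78 °C should brominate the enol silane, far more nucleophilic than the prenyl alkene, to give 2-bromo-1-[4-(3-methylbut-2-enyloxy)phenyl]ethanone F11.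
- F11 takes the place of 9 in step 5 (K2CO3, DMF, rt, no iodide needed) and gives 11.

## Further compounds

F1 | step 6 | 2-(1-hydroxyethyl)-4-methoxy-3,5-bis(methoxymethoxy)phenol (racemic) | COCOc1cc(O)c(C(C)O)c(OCOC)c1OC
F2 | step 6 | 1-[2-hydroxy-5-methoxy-4,6-bis(methoxymethoxy)phenyl]ethanone | COCOc1cc(O)c(C(C)=O)c(OCOC)c1OC
F3 | step 6 | (E)-3-(dimethylamino)-1-[2-hydroxy-5-methoxy-4,6-bis(methoxymethoxy)phenyl]prop-2-en-1-one | COCOc1cc(O)c(C(=O)/C=C/N(C)C)c(OCOC)c1OC
F4 | step 6 | 3-iodo-6-methoxy-5,7-bis(methoxymethoxy)-4H-chromen-4-one | COCOc1cc2occ(I)c(=O)c2c(OCOC)c1OC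
F5 | step 6 | 4,4,5,5-tetramethyl-2-[4-(3-methylbut-2-enyloxy)phenyl]-1,3,2-dioxaborolane | CC(C)=CCOc1ccc(cc1)B1OC(C)(C)C(C)(C)O1
F6 | step 8 | 6-methoxy-3-[4-(3-methylbut-2-enyloxy)phenyl]-5,7-bis(trimethylsilyloxy)-4H-chromen-4-one | COc1c(O[Si](C)(C)C)cc2occ(-c3ccc(OCC=C(C)C)cc3)c(=O)c2c1O[Si](C)(C)C
F7 | step 5 | 2-[4-(3-methylbut-2-enyloxy)phenyl]-2-oxoethyl formate | CC(C)=CCOc1ccc(cc1)C(=O)COC=O
F8 | step 5 | 2-hydroxy-1-[4-(3-methylbut-2-enyloxy)phenyl]ethanone | CC(C)=CCOc1ccc(cc1)C(=O)CO
F9 | step 4 | 1-[4-(3-methylbut-2-enyloxy)phenyl]ethanone | CC(C)=CCOc1ccc(cc1)C(C)=O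
F10 | step 4 | trimethyl({1-[4-(3-methylbut-2-enyloxy)phenyl]ethenyl}oxy)silane | CC(C)=CCOc1ccc(cc1)C(=C)O[Si](C)(C)C
F11 | step 4 | 2-bromo-1-[4-(3-methylbut-2-enyloxy)phenyl]ethanone | CC(C)=CCOc1ccc(cc1)C(=O)CBr
A1 | alternative 1 | 1,2-dimethoxy-1,3-bis(trimethylsilyloxy)buta-1,3-diene | COC(O[Si](C)(C)C)=C(OC)C(=C)O[Si](C)(C)C
A2 | alternative 1 | methyl 3-bromopropiolate | COC(=O)C#CBr
A3 | alternative 1 | methyl 6-bromo-2,4-dihydroxy-3-methoxybenzoate | COC(=O)c1c(Br)cc(O)c(OC)c1O
A4 | alternative 2 | (Z)-2-[4-(benzyloxy)phenyl]-3-[4-methoxy-3,5-bis(2,2-dimethylpropanoyloxy)phenoxy]prop-2-enoic acid | OC(=O)/C(=C\Oc1cc(OC(=O)C(C)(C)C)c(OC)c(OC(=O)C(C)(C)C)c1)c1ccc(OCc2ccccc2)cc1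
A5 | alternative 2 | (Z)-2-[4-(benzyloxy)phenyl]-3-[4-methoxy-3,5-bis(2,2-dimethylpropanoyloxy)phenoxy]prop-2-enoyl chloride | ClC(=O)/C(=C\Oc1cc(OC(=O)C(C)(C)C)c(OC)c(OC(=O)C(C)(C)C)c1)c1ccc(OCc2ccccc2)cc1
A6 | alternative 2 | 3-[4-(benzyloxy)phenyl]-6-methoxy-4-oxo-4H-chromene-5,7-diyl bis(2,2-dimethylpropanoate) | COc1c(OC(=O)C(C)(C)C)cc2occ(-c3ccc(OCc4ccccc4)cc3)c(=O)c2c1OC(=O)C(C)(C)C
A7 | alternative 3 | 4-methoxy-3,5-bis(methoxymethoxy)-2-(trimethylsilyl)phenyl trifluoromethanesulfonate | COCOc1cc(OS(=O)(=O)C(F)(F)F)c([Si](C)(C)C)c(OCOC)c1OC
A8 | alternative 3 | 4-methoxy-3,5-bis(methoxymethoxy)benzyne (1,2-didehydrobenzene numbering) | COCOC1=CC#CC(OCOC)=C1OC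
A9 | alternative 3 | methyl 2-[4-(3-methylbut-2-enyloxy)phenyl]-3-oxopropanoate | COC(=O)C(C=O)c1ccc(OCC=C(C)C)cc1
A10 | alternative 3 | 6-methoxy-5,7-bis(methoxymethoxy)-3-[4-(3-methylbut-2-enyloxy)phenyl]-4H-chromen-4-one (same compound as 15) | COCOc1cc2occ(-c3ccc(OCC=C(C)C)cc3)c(=O)c2c(OCOC)c1OC
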